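**Plan**
Retrosynthesis: the seven-membered lactone (C3–O–C17(=O)–C15–C14–C1–C2) is cut at O–C3 and at C17–C15, which releases CO2 and a seco-diene with an exocyclic methylidene at C3 on the oxonane and an alkenyl triflate at C15 on the cyclohexane. Earlier cuts: cyclohexane at C12–C13/C14–C1 (Diels–Alder), oxonane at C8–C9 (oxonium ylide [2,3] ring expansion of a tetrahydropyran), tetrahydropyran at C2–C3 (ketyl–acrylate cyclization).
Forward: tetrahydropyran, then the oxygen-bridged nine-membered ring together with the tetrahydrofuran, then the cyclohexane, then the lactone by stitching CO2 between C15 and C3, then one hydrogenation that removes every helper.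
Enabling feature: C15 and C3 are 1,5-related through C14–C1–C2 and sit trans on the C1–C2 bond of the tetrahydrofuran (C1, C2, O, C9, C10). They cannot bond to each other (that would be a trans-fused five/five system), but one O–C(=O) unit spans them as a trans-fused seven-membered ring. C15 is made nucleophilic as an alkenyl carbon (from the Diels–Alder acetyl group) and C3 electrophilic as a 1,1-disubstituted alkene.
Stereochemistry: one reagent-controlled reduction (the carbinol that becomes C6 of the tetrahydropyran) is relayed to C2 (cyclization), C9 (bridged rearrangement), C1/C14/C10 (cycloaddition anti to the six-carbon bridge, epimerization, protonation), C6/C7 (dihydroxylation of the outer face of the E-alkene), C11 (axial Grignard addition), C3 (anti iodolactonization) and C15 (hydrogenation).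

Key step: step 23

Remark: cladiellin numbering is used for all bicyclic and tricyclic compounds (the ether oxygen bridges C2 and C9; C16 is the methyl on C15, C17 the lactone carbonyl, C18 the methyl on C3).
Assumption: the THF solution of Grignard reagent 1 is taken as a commercial starting material.

**Step 1**
Reactants: 1 2-(1,3-dioxan-2-yl)ethylmagnesium bromide; 2 methacrolein
Product: 3 rac-1-(1,3-dioxan-2-yl)-4-methylpent-4-en-3-ol
Conditions: THF, −78 → 0 °C; aq. NH4Cl
Reagents that add atoms: none
Why: Grignard 1,2-addition to the enal gives the isopropenyl carbinol that carries C3 (acetal carbon) to C8 as a racemate.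

**Step 2**
Reactants: 3 rac-1-(1,3-dioxan-2-yl)-4-methylpent-4-en-3-ol
Product: 4 1-(1,3-dioxan-2-yl)-4-methylpent-4-en-3-one
Conditions: Dess–Martin periodinane, pyridine, CH2Cl2, 0 °C → rt
Reagents that add atoms: none
Why: Buffered Dess–Martin oxidation of the allylic alcohol leaves the acetal intact and gives the enone needed for a reagent-controlled reduction.

**Step 3**
Reactants: 4 1-(1,3-dioxan-2-yl)-4-methylpent-4-en-3-one
Product: 5 (S)-1-(1,3-dioxan-2-yl)-4-methylpent-4-en-3-ol
Conditions: (R)-2-methyl-CBS-oxazaborolidine (10 mol%), catecholborane, toluene, −78 °C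
Reagents that add atoms: none
Why: Corey–Bakshi–Shibata reduction in which the isopropenyl group acts as the large substituent, so the (R)-catalyst should give the (S)-carbinol, the only stereocenter set by a chiral reagent.

**Step 4**
Reactants: 5 (S)-1-(1,3-dioxan-2-yl)-4-methylpent-4-en-3-ol; 6 ethyl propiolate
Product: 7 ethyl (E)-3-{[(3S)-1-(1,3-dioxan-2-yl)-4-methylpent-4-en-3-yl]oxy}acrylate
Conditions: N-methylmorpholine, CH2Cl2, rt
Reagents that add atoms: none
Why: Amine-catalysed oxa-Michael addition of the alcohol to the propiolate gives the (E)-β-alkoxyacrylate that serves as radical acceptor in the ring closure.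

**Step 5**
Reactants: 7 ethyl (E)-3-{[(3S)-1-(1,3-dioxan-2-yl)-4-methylpent-4-en-3-yl]oxy}acrylate
Product: 8 ethyl (E)-3-{[(3S)-2-methyl-6-oxohex-1-en-3-yl]oxy}acrylate
Conditions: AcOH/H2O (4:1), 60 °C
Reagents that add atoms: water, O
Why: Acid hydrolysis of the 1,3-dioxane unmasks the aldehyde (C3) while the vinylogous carbonate and the allylic ether should survive.

**Step 6**
Reactants: 8 ethyl (E)-3-{[(3S)-2-methyl-6-oxohex-1-en-3-yl]oxy}acrylate
Product: 9 ethyl 2-[(2S,3R,6S)-3-hydroxy-6-(prop-1-en-2-yl)tetrahydropyran-2-yl]acetate (2,6-cis and 2,3-trans)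
Conditions: SmI2 (3 equiv), MeOH, THF, 0 °C
Reagents that add atoms: none
Why: Samarium diiodide ketyl–olefin reductive cyclization (6-exo-trig) forms C2–C3 through a chair transition state with the acrylate and the isopropenyl group equatorial, which sets C2 cis to C6 and the C3 hydroxyl trans to C2.

**Step 7**
Reactants: 9 ethyl 2-[(2S,3R,6S)-3-hydroxy-6-(prop-1-en-2-yl)tetrahydropyran-2-yl]acetate
Product: 10 the 3-O-tert-butyldimethylsilyl ether of 9
Conditions: TBSOTf, 2,6-lutidine, CH2Cl2, −78 °C
Reagents that add atoms: tert-butyldimethylsilyl triflate, CC(C)(C)[Si](C)(C)OS(=O)(=O)C(F)(F)F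
Why: Silylation protects O-3 as a bulky, weakly nucleophilic ether that will not compete with the ring oxygen for the carbenoid in step 10.

**Step 8**
Reactants: 10 the 3-O-tert-butyldimethylsilyl ether of 9
Product: 11 2-[(2S,3R,6S)-3-(tert-butyldimethylsilyloxy)-6-(prop-1-en-2-yl)tetrahydropyran-2-yl]acetic acid
Conditions: LiOH, THF/MeOH/H2O, rt; then 1 M HCl to pH 4
Reagents that add atoms: lithium hydroxide, [Li+].[OH-]
Why: Saponification of the ethyl ester gives the acid needed for homologation to the diazoketone.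

**Step 9**
Reactants: 11 2-[(2S,3R,6S)-3-(tert-butyldimethylsilyloxy)-6-(prop-1-en-2-yl)tetrahydropyran-2-yl]acetic acid
Product: 13 1-diazo-3-[(2S,3R,6S)-3-(tert-butyldimethylsilyloxy)-6-(prop-1-en-2-yl)tetrahydropyran-2-yl]propan-2-one, via isobutyl carbonic anhydride 12 (not isolated)
Conditions: i-BuOCOCl, Et3N, Et2O, 0 °C; then CH2N2, Et2O, 0 °C → rt
Reagents that add atoms: isobutyl chloroformate, CC(C)COC(=O)Cl (atoms kept only in 12); diazomethane, C=[N+]=[N-]
Why: Acylation of diazomethane by the mixed anhydride gives the α-diazoketone whose diazo carbon becomes C9.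

**Step 10**
Reactants: 13 1-diazo-3-[(2S,3R,6S)-3-(tert-butyldimethylsilyloxy)-6-(prop-1-en-2-yl)tetrahydropyran-2-yl]propan-2-one
Product: 14 E-bicyclic ketone: 2,9-oxygen-bridged (6E)-oxonene with the C10 ketone in the tetrahydrofuranone ring, 7-methyl and 3-OTBS
Conditions: Rh2(NHCOC3F7)4 (2 mol%), THF, reflux, slow addition
Reagents that add atoms: none
Why: Rhodium carbenoid formation, attack by the ring oxygen to give a bicyclic oxonium ylide and [2,3]-sigmatropic rearrangement form C8–C9 and expand the tetrahydropyran by three atoms to the oxonene bridged by the new tetrahydrofuranone; the C6 stereocenter is traded for C9, which must be cis to C2 across the bridging oxygen, and the electron-poor amidate catalyst is chosen because it should favour the E-alkene.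

**Step 11**
Reactants: 14 E-bicyclic ketone
Product: 15 enol triflate of 14 (C1=C10, triflate on C10)
Conditions: NaHMDS, PhNTf2, THF, −78 °C
Reagents that add atoms: N-phenylbis(trifluoromethanesulfonimide), O=S(=O)(N(c1ccccc1)S(=O)(=O)C(F)(F)F)C(F)(F)F
Why: Kinetic enolization toward the C1 methylene (not the bridgehead C9) and O-triflation give the coupling handle and remove the ketone before the diol is made.

**Step 12**
Reactants: 15 enol triflate of 14
Product: 16 6,7-diol of 15
Conditions: OsO4 (5 mol%), NMO, acetone/H2O, rt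
Reagents that add atoms: osmium tetroxide (catalytic oxygen carrier), O=[Os](=O)(=O)=O; N-methylmorpholine N-oxide, C[N+]1([O-])CCOCC1; water, O
Why: Catalytic syn-dihydroxylation (Upjohn conditions) of the strained, electron-rich E-alkene in preference to the electron-poor enol triflate; osmium can reach only the outer face of the trans-cycloalkene, whose planar chirality was fixed in step 10, which should set C6 and C7.

**Step 13**
Reactants: 16 6,7-diol of 15
Product: 17 6-O-methyl ether of 16 (7-OH free)
Conditions: Me3OBF4, 1,8-bis(dimethylamino)naphthalene, CH2Cl2, 0 °C → rt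
Reagents that add atoms: trimethyloxonium tetrafluoroborate, C[O+](C)C.F[B-](F)(F)F
Why: O-Methylation with the oxonium salt under non-basic conditions should select the secondary C6 hydroxyl over the hindered tertiary C7 hydroxyl.

**Step 14**
Reactants: 17 6-O-methyl ether of 16
Product: 18 7-O-benzyloxymethyl ether of 17
Conditions: BOMCl, i-Pr2NEt, Bu4NI, 1,2-dichloroethane, 50 °C
Reagents that add atoms: benzyl chloromethyl ether, ClCOCc1ccccc1
Why: Alkylation of the tertiary alcohol as a BOM acetal masks O-7 (a transannular nucleophile toward C3) with a group stable to fluoride, base and organometallics and removable by hydrogenolysis in the last step.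

**Step 15**
Reactants: 18 7-O-benzyloxymethyl ether of 17; 19 tributyl(1-ethoxyvinyl)stannane
Product: 20 2-ethoxydiene (C1=C10–C11(OEt)=C12)
Conditions: Pd(PPh3)4 (5 mol%), LiCl, THF, reflux
Reagents that add atoms: none
Why: Stille coupling of the enol triflate installs C11 and C12 as an electron-rich diene.

**Step 16**
Reactants: 20 2-ethoxydiene; 21 methyl vinyl ketone
Product: 23 tricyclic 14-acetyl enol ether (acetyl trans to C2 on the C1–C14 bond), via 14-epimeric cycloadduct 22 (not isolated)
Conditions: toluene, 110 °C, sealed tube; then K2CO3, MeOH, rt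
Reagents that add atoms: none
Why: Diels–Alder reaction with para regiochemistry forms C12–C13 and C14–C1, the dienophile adding to the dihydrofuran face anti to the six-carbon bridge (sets C1), and base equilibrates the kinetic C14 epimer to the equatorial acetyl compound.

**Step 17**
Reactants: 23 tricyclic 14-acetyl enol ether
Product: 24 alkenyl triflate (C15(OTf)=C16H2) of 23
Conditions: KHMDS, THF, −78 °C; then PhNTf2
Reagents that add atoms: N-phenylbis(trifluoromethanesulfonimide), O=S(=O)(N(c1ccccc1)S(=O)(=O)C(F)(F)F)C(F)(F)F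
Why: Kinetic deprotonation of the methyl ketone at CH3 and O-triflation turn C15 into a latent nucleophilic alkenyl carbon and mask the ketone before C11 is unveiled.

**Step 18**
Reactants: 24 alkenyl triflate of 23
Product: 26 3-hydroxy-11-ketone (cis-fused at C1–C10), via 3-hydroxy enol ether 25 (not isolated)
Conditions: HF·pyridine, pyridine, THF, 0 °C → rt; then 1 M HCl, THF, 0 °C
Reagents that add atoms: water, O
Why: Fluoride desilylation followed by acid hydrolysis of the enol ether frees O-3 and the C11 ketone; C10 is protonated to the cis ring fusion, which is also the isomer reached by enolization.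

**Step 19**
Reactants: 26 3-hydroxy-11-ketone
Product: 27 11-methyl-3,11-diol
Conditions: MeMgCl, LaCl3·2LiCl, THF, −78 → −40 °C
Reagents that add atoms: methylmagnesium chloride, C[Mg]Cl
Why: Lanthanum-promoted Grignard addition (little enolization); in the chair with C9 axial on C10 the methyl enters axially on the face anti to C9, which puts the C11 oxygen cis to the tetrahydrofuran ring as in the target.

**Step 20**
Reactants: 27 11-methyl-3,11-diol
Product: 28 3-ketone (11-OH free)
Conditions: Dess–Martin periodinane, pyridine, CH2Cl2, rt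
Reagents that add atoms: none
Why: Dess–Martin oxidation of the secondary C3 alcohol; the tertiary C11 alcohol cannot be oxidized.

**Step 21**
Reactants: 28 3-ketone
Product: 29 3-methylidene compound (11-OH free)
Conditions: Ph3PCH3Br (excess), KHMDS, THF, 0 °C → rt
Reagents that add atoms: methyltriphenylphosphonium bromide (as its ylide), C[P+](c1ccccc1)(c1ccccc1)c1ccccc1.[Br-]
Why: Wittig methylenation converts the C3 ketone into the 1,1-disubstituted alkene that is the latent electrophilic terminus (C18 is introduced as CH2); C2 is a bridgehead and cannot epimerize.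

**Step 22**
Reactants: 29 3-methylidene compound
Product: 30 seco-diene: 11-acetate with C3 methylidene and C15 alkenyl triflate
Conditions: Ac2O, DMAP, Et3N, CH2Cl2, 40 °C
Reagents that add atoms: acetic anhydride, CC(=O)OC(C)=O
Why: DMAP-catalysed acylation of the only free hydroxyl installs the tertiary acetate and removes O-11 as a competing nucleophile for the key step.

**Step 23**
Reactants: 30 seco-diene; 31 carbon dioxide
Product: 33 α-methylene iodolactone (C18 as CH2I), via acrylate carboxylate 32 (not isolated)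
Conditions: CoI2(2,9-dimethyl-1,10-phenanthroline) (10 mol%), Mn powder, CO2 (1 atm), DMA, rt; then filtered from Mn under Ar; I2, NaHCO3, MeCN, 0 °C → rt, dark
Reagents that add atoms: iodine, II
Why: Oxidative addition of the alkenyl triflate to low-valent cobalt and insertion of CO2 into the C15–Co bond (Mn as terminal reductant) form C17–C15 and give the 2-substituted acrylate 32; iodine then forms an iodonium ion on the electron-rich C3=CH2 bond and the tethered carboxylate opens it at the tertiary carbon, forming O–C3. The closest known reaction types are the cobalt/manganese reductive carboxylation of alkenyl triflates with CO2 and the iodolactonization of ω-alkenoic acids to seven-membered lactones. The lactone ring (C3–O–C17–C15–C14–C1–C2) closes in the 7-exo-trig mode, with CH2I left outside the ring. The new stereocenter C3 is set by anti addition: iodine takes the exposed outer face of the methylidene and the carboxylate, tethered through C1 on C2, reaches C3 only from the face syn to the C1–C2 bond (H-2 eclipsing the C=CH2 bond to avoid 1,3-allylic strain), so the lactone oxygen ends cis to C1 and CH2I trans. The step needs CO2 capture to beat 5-exo carbometalation of C3=CH2, which is secured because C15 and C3 are trans on the C1–C2 bond of the tetrahydrofuran (a direct C15–C3 bond would give a trans-fused bicyclo[3.3.0] system); it also needs iodine to attack C3=CH2 and not the acrylate alkene, which is secured by the electron-poor character of the acrylate and by O-7 and O-11 being masked as BOM ether and acetate.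

**Step 24**
Reactants: 33 α-methylene iodolactone
Product: 34 target compound CNP0238771.1
Conditions: H2 (1 atm), Pd(OH)2/C, NaHCO3, EtOAc, rt
Reagents that add atoms: none
Why: One heterogeneous hydrogenation should remove all three helpers: hydrogenolysis of the neopentyl C–I bond (CH2I becomes the C18 methyl), hydrogenolysis of the BOM ether (frees the C7 hydroxyl), and syn addition of H2 to the exocyclic alkene from the lactone face that carries H-14 and H-2, away from the ether oxygen and C4 of the oxonane, which sets C15.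

**Compound list**
1 | 2-(1,3-dioxan-2-yl)ethylmagnesium bromide | Br[Mg]CCC1OCCCO1 | starting material
2 | methacrolein | CC(=C)C=O | starting material
3 | rac-1-(1,3-dioxan-2-yl)-4-methylpent-4-en-3-ol | CC(=C)C(O)CCC1OCCCO1 | intermediate
4 | 1-(1,3-dioxan-2-yl)-4-methylpent-4-en-3-one | CC(=C)C(=O)CCC1OCCCO1 | intermediate
5 | (S)-1-(1,3-dioxan-2-yl)-4-methylpent-4-en-3-ol | C=C(C)[C@@H](O)CCC1OCCCO1 | intermediate
6 | ethyl propiolate | CCOC(=O)C#C | starting material
7 | ethyl (E)-3-{[(3S)-1-(1,3-dioxan-2-yl)-4-methylpent-4-en-3-yl]oxy}acrylate | CCOC(=O)/C=C/O[C@@H](CCC1OCCCO1)C(C)=C | intermediate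
8 | ethyl (E)-3-{[(3S)-2-methyl-6-oxohex-1-en-3-yl]oxy}acrylate | CCOC(=O)/C=C/O[C@@H](CCC=O)C(C)=C | intermediate
9 | ethyl 2-[(2S,3R,6S)-3-hydroxy-6-(prop-1-en-2-yl)tetrahydropyran-2-yl]acetate | CCOC(=O)C[C@H]1[C@H](O)CC[C@@H](C(C)=C)O1 | intermediate
10 | 3-O-TBS ether of 9 | CCOC(=O)C[C@H]1[C@H](O[Si](C)(C)C(C)(C)C)CC[C@@H](C(C)=C)O1 | intermediate
11 | 2-[(2S,3R,6S)-3-(TBS-oxy)-6-(prop-1-en-2-yl)tetrahydropyran-2-yl]acetic acid | OC(=O)C[C@H]1[C@H](O[Si](C)(C)C(C)(C)C)CC[C@@H](C(C)=C)O1 | intermediate
12 | isobutyl carbonic anhydride of 11 | CC(C)COC(=O)OC(=O)C[C@H]1[C@H](O[Si](C)(C)C(C)(C)C)CC[C@@H](C(C)=C)O1 | intermediate (not isolated)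
13 | diazoketone of 11 | [N-]=[N+]=CC(=O)C[C@H]1[C@H](O[Si](C)(C)C(C)(C)C)CC[C@@H](C(C)=C)O1 | intermediate
14 | E-bicyclic ketone (C10 ketone, (6E)-alkene, 7-methyl, 3-OTBS) | O=C1C[C@@H]2O[C@H]1C/C(C)=C/CC[C@H]2O[Si](C)(C)C(C)(C)C | intermediate
15 | enol triflate of 14 | O=S(=O)(OC1=C[C@@H]2O[C@H]1C/C(C)=C/CC[C@H]2O[Si](C)(C)C(C)(C)C)C(F)(F)F | intermediate
16 | 6,7-diol of 15 | O=S(=O)(OC1=C[C@@H]2O[C@H]1C[C@@](C)(O)[C@H](O)CC[C@H]2O[Si](C)(C)C(C)(C)C)C(F)(F)F | intermediate
17 | 6-O-methyl ether of 16 | O=S(=O)(OC1=C[C@@H]2O[C@H]1C[C@@](C)(O)[C@H](OC)CC[C@H]2O[Si](C)(C)C(C)(C)C)C(F)(F)F | intermediate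
18 | 7-O-BOM ether of 17 | O=S(=O)(OC1=C[C@@H]2O[C@H]1C[C@@](C)(OCOCc3ccccc3)[C@H](OC)CC[C@H]2O[Si](C)(C)C(C)(C)C)C(F)(F)F | intermediate
19 | tributyl(1-ethoxyvinyl)stannane | CCCC[Sn](CCCC)(CCCC)C(=C)OCC | starting material
20 | 2-ethoxydiene | C=C(OCC)C1=C[C@@H]2O[C@H]1C[C@@](C)(OCOCc3ccccc3)[C@H](OC)CC[C@H]2O[Si](C)(C)C(C)(C)C | intermediate
21 | methyl vinyl ketone | CC(=O)C=C | starting material
22 | 14-epimeric cycloadduct | CO[C@@H]1CC[C@@H](O[Si](C)(C)C(C)(C)C)[C@@H]2[C@H]3[C@@H](C(C)=O)CCC(OCC)=C3[C@@H](O2)C[C@@]1(C)OCOCc4ccccc4 | intermediate (not isolated)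
23 | tricyclic 14-acetyl enol ether | CO[C@@H]1CC[C@@H](O[Si](C)(C)C(C)(C)C)[C@@H]2[C@H]3[C@H](C(C)=O)CCC(OCC)=C3[C@@H](O2)C[C@@]1(C)OCOCc4ccccc4 | intermediate
24 | alkenyl triflate of 23 | CO[C@@H]1CC[C@@H](O[Si](C)(C)C(C)(C)C)[C@@H]2[C@H]3[C@H](C(=C)OS(=O)(=O)C(F)(F)F)CCC(OCC)=C3[C@@H](O2)C[C@@]1(C)OCOCc4ccccc4 | intermediate
25 | 3-hydroxy enol ether | CO[C@@H]1CC[C@@H](O)[C@@H]2[C@H]3[C@H](C(=C)OS(=O)(=O)C(F)(F)F)CCC(OCC)=C3[C@@H](O2)C[C@@]1(C)OCOCc4ccccc4 | intermediate (not isolated)
26 | 3-hydroxy-11-ketone | CO[C@@H]1CC[C@@H](O)[C@@H]2[C@H]3[C@H](C(=C)OS(=O)(=O)C(F)(F)F)CCC(=O)[C@H]3[C@@H](O2)C[C@@]1(C)OCOCc4ccccc4 | intermediate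
27 | 11-methyl-3,11-diol | CO[C@@H]1CC[C@@H](O)[C@@H]2[C@H]3[C@H](C(=C)OS(=O)(=O)C(F)(F)F)CC[C@@](C)(O)[C@H]3[C@@H](O2)C[C@@]1(C)OCOCc4ccccc4 | intermediate
28 | 3-ketone | CO[C@@H]1CCC(=O)[C@@H]2[C@H]3[C@H](C(=C)OS(=O)(=O)C(F)(F)F)CC[C@@](C)(O)[C@H]3[C@@H](O2)C[C@@]1(C)OCOCc4ccccc4 | intermediate
29 | 3-methylidene compound | CO[C@@H]1CCC(=C)[C@@H]2[C@H]3[C@H](C(=C)OS(=O)(=O)C(F)(F)F)CC[C@@](C)(O)[C@H]3[C@@H](O2)C[C@@]1(C)OCOCc4ccccc4 | intermediate
30 | seco-diene 11-acetate | CO[C@@H]1CCC(=C)[C@@H]2[C@H]3[C@H](C(=C)OS(=O)(=O)C(F)(F)F)CC[C@@](C)(OC(C)=O)[C@H]3[C@@H](O2)C[C@@]1(C)OCOCc4ccccc4 | intermediate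
31 | carbon dioxide | O=C=O | starting material
32 | acrylate carboxylate (manganese salt, drawn as the anion) | CO[C@@H]1CCC(=C)[C@@H]2[C@H]3[C@H](C(=C)C([O-])=O)CC[C@@](C)(OC(C)=O)[C@H]3[C@@H](O2)C[C@@]1(C)OCOCc4ccccc4 | intermediate (not isolated)
33 | α-methylene iodolactone | CO[C@@H]1CC[C@]2(CI)OC(=O)C(=C)[C@@H]3CC[C@@](C)(OC(C)=O)[C@@H]4[C@H]3[C@@H]2O[C@H]4C[C@@]1(C)OCOCc5ccccc5 | intermediate
34 | CNP0238771.1 | CO[C@@H]1CC[C@]2(C)OC(=O)[C@H](C)[C@@H]3CC[C@@](C)(OC(C)=O)[C@@H]4[C@H]3[C@@H]2O[C@H]4C[C@@]1(C)O | target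

Total step count: 24. Longest linear sequence: 24 steps (from 1 and 2 to 34).

**Steps most likely to fail**

Step 23. The alkenyl–cobalt intermediate may be protonated or may add to the C3 methylidene before CO2 is captured. The seven-membered ring closure may be slow enough for the iodonium ion to be intercepted across the ring by O-7 or by water. The carboxylate may attack the wrong face of C3. The fallback builds the lactone the other way round (O–C17 and C17–C15) by known chemistry and sets out from 28. MeMgCl with LaCl3·2LiCl should add to the C3 ketone from the exposed face to give the 3-methyl-3,11-diol alkenyl triflate F1. Pd(PPh3)4, CO (1 atm), Et3N, DMF, 60 °C then closes the lactone by intramolecular alkoxycarbonylation (only the C3 hydroxyl can reach the acyl-palladium) to the α-methylene lactone 11-ol F2. Ac2O/DMAP gives the α-methylene lactone 11-acetate F3, and hydrogenation under the conditions of step 24 comes back to the route at 34.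

Step 24. Hydrogen may be delivered to the wrong face of the exocyclic alkene (C15 epimer). Iodide may poison the catalyst so that the BOM ether stays, or the β-acyloxy alkyl iodide may eliminate back to the alkenoic acid on palladium. The fallback sets C15 with a chiral catalyst before ring closure and sets out from 30. The cobalt-catalysed carboxylation is run alone and worked up with acid to the acrylic acid F4. Ru(OAc)2[(R)-BINAP], H2, MeOH hydrogenates only the carboxylate-bound alkene and should set C15 as in the 2-arylpropanoic acid series, giving the saturated acid F5. I2/NaHCO3 in MeCN closes the saturated iodolactone F6. Bu3SnH/AIBN removes iodine by a radical chain (no acrylate is present any more) to the saturated lactone BOM ether F7, and H2, Pd(OH)2/C cleaves the BOM ether to come back at 34.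

Step 10. The ylide rearrangement may give too little of the E-alkene (the same fallback serves if osmium in step 12 attacks the wrong alkene face). The fallback uses anti addition to the Z-alkene in place of syn addition to the E-alkene and sets out from 13. Cu(hfacac)2 in CH2Cl2 at reflux should give the Z-bicyclic ketone F8. m-CPBA with NaHCO3 epoxidizes the Z-alkene on its exposed face to the epoxy ketone F9. NaOMe in MeOH opens the epoxide by SN2 attack at the secondary C6 to the 6-methoxy-7-hydroxy ketone F10, and enol triflate formation (NaHMDS 2.2 equiv, PhNTf2) comes back to the route at 17.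

**Further compounds**
F1 | step 23 | 3-methyl-3,11-diol alkenyl triflate | CO[C@@H]1CC[C@](C)(O)[C@@H]2[C@H]3[C@H](C(=C)OS(=O)(=O)C(F)(F)F)CC[C@@](C)(O)[C@H]3[C@@H](O2)C[C@@]1(C)OCOCc4ccccc4
F2 | step 23 | α-methylene lactone 11-ol | CO[C@@H]1CC[C@]2(C)OC(=O)C(=C)[C@@H]3CC[C@@](C)(O)[C@@H]4[C@H]3[C@@H]2O[C@H]4C[C@@]1(C)OCOCc5ccccc5
F3 | step 23 | α-methylene lactone 11-acetate | CO[C@@H]1CC[C@]2(C)OC(=O)C(=C)[C@@H]3CC[C@@](C)(OC(C)=O)[C@@H]4[C@H]3[C@@H]2O[C@H]4C[C@@]1(C)OCOCc5ccccc5
F4 | step 24 | acrylic acid | CO[C@@H]1CCC(=C)[C@@H]2[C@H]3[C@H](C(=C)C(=O)O)CC[C@@](C)(OC(C)=O)[C@H]3[C@@H](O2)C[C@@]1(C)OCOCc4ccccc4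
F5 | step 24 | saturated acid | CO[C@@H]1CCC(=C)[C@@H]2[C@H]3[C@H]([C@@H](C)C(=O)O)CC[C@@](C)(OC(C)=O)[C@H]3[C@@H](O2)C[C@@]1(C)OCOCc4ccccc4
F6 | step 24 | saturated iodolactone | CO[C@@H]1CC[C@]2(CI)OC(=O)[C@H](C)[C@@H]3CC[C@@](C)(OC(C)=O)[C@@H]4[C@H]3[C@@H]2O[C@H]4C[C@@]1(C)OCOCc5ccccc5
F7 | step 24 | saturated lactone BOM ether | CO[C@@H]1CC[C@]2(C)OC(=O)[C@H](C)[C@@H]3CC[C@@](C)(OC(C)=O)[C@@H]4[C@H]3[C@@H]2O[C@H]4C[C@@]1(C)OCOCc5ccccc5
F8 | step 10 | Z-bicyclic ketone | O=C1C[C@@H]2O[C@H]1C/C(C)=C\CC[C@H]2O[Si](C)(C)C(C)(C)C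
F9 | step 10 | epoxy ketone | O=C1C[C@@H]2O[C@H]1C[C@@]3(C)O[C@H]3CC[C@H]2O[Si](C)(C)C(C)(C)C
F10 | step 10 | 6-methoxy-7-hydroxy ketone | O=C1C[C@@H]2O[C@H]1C[C@@](C)(O)[C@H](OC)CC[C@H]2O[Si](C)(C)C(C)(C)C
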